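**Assumption:** daucane numbering is used for positions (C1 = methyl-bearing quaternary ring-fusion carbon, C4 = isopropyl carbinol, C5 = ring-fusion CH, C6 = ester carbinol, C8 = methylidene carbon, C9 = allylic carbinol, C10 = ring CH2). AllylMgBr, Me3Al, i-PrMgCl and CO2 are bought and numbered as starting materials.

## Retrosynthetic overview

1. Ferugin ⇐ aryl silyl ether 16 ⇐ C8–C9 bond by SmI2 ketyl–alkyne 7-exo-dig radical cyclization of alkynyl aldehyde 15. The seven-membered ring is closed last, and this step sets C9 and the exocyclic methylene.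
2. 15 ⇐ ozonolysis of the allyl group of 14; the C6 ester comes from diol 10 and acid 13 (4-bromophenol + CO2).
3. 10 ⇐ isopropyl addition to cyclopentanone 8 (sets C4).
4. 8 ⇐ anti-aldol of the regiodefined enolate from 5 with but-3-ynal (sets C5 and C6).
5. 5 ⇐ catalytic asymmetric conjugate methylation of 3-allylcyclopentenone 3 (sets C1) ⇐ 3-methoxycyclopentenone + allylMgBr. The five-membered ring is present from the start.

## Route

**Step 1**
Reactants: 1, 3-methoxycyclopent-2-en-1-one; 2, allylmagnesium bromide
Product: 3, 3-(prop-2-en-1-yl)cyclopent-2-en-1-one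
Conditions: 2 (1.2 equiv), THF, 0 °C; then 1 M HCl, 0 °C
Reagents that add atoms: allylmagnesium bromide, C=CC[Mg]Br; water, O (new carbonyl oxygen)
Why: Stork–Danheiser transposition (1,2-addition to the vinylogous ester, then acid hydrolysis of the enol ether and dehydration) gives the 3-allyl enone; no stereocentre is formed.

**Step 2**
Reactants: 3; 4, trimethylaluminium
Product: 5, trimethyl{[(3R)-3-methyl-3-(prop-2-en-1-yl)cyclopent-1-en-1-yl]oxy}silane
Conditions: Cu(OTf)2 (5 mol%), chiral sulfonate-bridged NHC–Ag complex (2.5 mol%), Me3Al (2 equiv), THF, −78 °C; then TMSOTf, −78 → 0 °C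
Reagents that add atoms: trimethylaluminium, C[Al](C)C; TMSOTf, C[Si](C)(C)OS(=O)(=O)C(F)(F)F
Why: Cu–NHC-catalysed asymmetric conjugate addition of R3Al to a β-substituted cyclopentenone delivers methyl to one enone face (ligand enantiomer chosen for 3R = C1 of the target), and O-silylation of the aluminium enolate fixes the enolate regiochemistry toward C5.

**Step 3**
Reactants: 6, but-3-yn-1-ol
Product: 7, but-3-ynal
Conditions: Dess–Martin periodinane, NaHCO3, CH2Cl2, 0 °C; washed (NaHCO3/Na2S2O3), dried solution used at once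
Reagents that add atoms: none
Why: Buffered Dess–Martin oxidation gives the sensitive β,γ-alkynyl aldehyde without base-induced isomerisation to the allenyl aldehyde.

**Step 4**
Reactants: 5; 7
Product: 8, (2S,3R)-2-[(1S)-1-hydroxybut-3-yn-1-yl]-3-methyl-3-(prop-2-en-1-yl)cyclopentan-1-one
Conditions: MeLi, THF, 0 °C; (c-C6H11)2BCl, −78 °C; then 7 (1.5 equiv), −78 °C; H2O2, pH 7 buffer, MeOH, 0 °C
Reagents that add atoms: none (both partners are numbered reactants)
Why: MeLi releases the regiodefined enolate, which as its (E)-enol borinate reacts through a closed Zimmerman–Traxler chair to give the anti aldol (C5/C6); the aldehyde approaches the face syn to the C1 methyl and anti to the larger allyl arm, but this methyl-versus-allyl bias is only moderate (about 4:1 expected), so the minor C5 epimer is removed by chromatography.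

**Step 5**
Reactants: 8; 9, isopropylmagnesium chloride
Product: 10, (1R,2S,3R)-2-[(1S)-1-hydroxybut-3-yn-1-yl]-3-methyl-1-(propan-2-yl)-3-(prop-2-en-1-yl)cyclopentan-1-ol
Conditions: LaCl3·2LiCl (or anhydrous CeCl3), i-PrMgCl (4 equiv), THF, −78 → −20 °C
Reagents that add atoms: isopropylmagnesium chloride, CC(C)[Mg]Cl
Why: Lanthanide-promoted Grignard 1,2-addition suppresses enolisation and retro-aldol, and the nucleophile attacks the ketone face anti to the adjacent C5 side chain, so isopropyl ends trans and OH cis to that chain (C4 = R).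

**Step 6**
Reactants: 11, 4-bromophenol; 12, carbon dioxide
Product: 13, 4-[(tert-butyldimethylsilyl)oxy]benzoic acid
Conditions: NaH, TBSCl (1.0 equiv), THF, 0 °C → rt; then n-BuLi, −78 °C; CO2 (g); aqueous citric acid work-up
Reagents that add atoms: TBSCl, CC(C)(C)[Si](C)(C)Cl; carbon dioxide, O=C=O
Why: One-pot O-silylation, bromine–lithium exchange and carboxylation of the aryllithium give the protected acid; no stereocentre.

**Step 7**
Reactants: 10; 13
Product: 14, (1S)-1-[(1S,2R,5R)-2-hydroxy-5-methyl-2-(propan-2-yl)-5-(prop-2-en-1-yl)cyclopentyl]but-3-yn-1-yl 4-[(tert-butyldimethylsilyl)oxy]benzoate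
Conditions: EDC·HCl, DMAP, CH2Cl2, rt
Reagents that add atoms: none beyond 13
Why: Steglich esterification acylates only the secondary C6–OH (the tertiary C4–OH is inert) with retention at C6.

**Step 8**
Reactants: 14
Product: 15, (1S)-1-[(1S,2R,5R)-2-hydroxy-5-methyl-5-(2-oxoethyl)-2-(propan-2-yl)cyclopentyl]but-3-yn-1-yl 4-[(tert-butyldimethylsilyl)oxy]benzoate
Conditions: O3, CH2Cl2, −78 °C (Sudan III end-point); then PPh3, −78 °C → rt
Reagents that add atoms: ozone, [O-][O+]=O (one O retained)
Why: Ozonolysis cleaves the monosubstituted alkene far faster than the terminal alkyne or the aryl ring and unveils the C9 aldehyde; C4–OH is trans to the CH2CHO arm, so no lactol forms.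

**Step 9 (key step)**
Reactants: 15
Product: 16, (3R,3aS,4S,7S,8aR)-3,7-dihydroxy-8a-methyl-6-methylidene-3-(propan-2-yl)decahydroazulen-4-yl 4-[(tert-butyldimethylsilyl)oxy]benzoate
Conditions: SmI2 (4 equiv), HMPA (12 equiv), t-BuOH (2 equiv), THF, 0 °C, slow addition of 15 (final 0.005 M)
Reagents that add atoms: none
Why: Proposed new method: SmI2–HMPA reduces the aldehyde to a C9 ketyl radical that adds 7-exo-dig to the internal alkyne carbon C8, and the vinyl radical is quenched (H from THF, or reduction and protonation by t-BuOH) to the exocyclic methylene, forming the C8–C9 bond and the seven-membered ring; in the chair-like transition state the bulky O–Sm(HMPA)n group sits pseudo-equatorial, away from the axial C1 methyl, giving 9S (OH trans to the angular methyl); the closest known chemistry is SmI2/HMPA 5- and 6-exo-dig ketyl–alkyne cyclisation to 2-methylenecycloalkanols and SmI2 ketyl–olefin closure of 7- and 8-membered rings.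

**Step 10**
Reactants: 16
Product: 17, ferugin, (3R,3aS,4S,7S,8aR)-3,7-dihydroxy-8a-methyl-6-methylidene-3-(propan-2-yl)decahydroazulen-4-yl 4-hydroxybenzoate
Conditions: TBAF, AcOH, THF, 0 °C
Reagents that add atoms: none
Why: Buffered fluoride cleaves the aryl silyl ether without ester cleavage or acyl migration; no stereocentre is touched.

## Compound list

1 | 3-methoxycyclopent-2-en-1-one | COC1=CC(=O)CC1 | starting material
2 | allylmagnesium bromide | C=CC[Mg]Br | starting material
3 | 3-(prop-2-en-1-yl)cyclopent-2-en-1-one | C=CCC1=CC(=O)CC1 | intermediate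
4 | trimethylaluminium | C[Al](C)C | starting material
5 | trimethyl{[(3R)-3-methyl-3-(prop-2-en-1-yl)cyclopent-1-en-1-yl]oxy}silane | C=CC[C@@]1(C)CCC(O[Si](C)(C)C)=C1 | intermediate
6 | but-3-yn-1-ol | C#CCCO | starting material
7 | but-3-ynal | C#CCC=O | intermediate
8 | (2S,3R)-2-[(1S)-1-hydroxybut-3-yn-1-yl]-3-methyl-3-(prop-2-en-1-yl)cyclopentan-1-one | C#CC[C@H](O)[C@@H]1[C@@](C)(CC=C)CCC1=O | intermediate
9 | isopropylmagnesium chloride | CC(C)[Mg]Cl | starting material
10 | (1R,2S,3R)-2-[(1S)-1-hydroxybut-3-yn-1-yl]-3-methyl-1-(propan-2-yl)-3-(prop-2-en-1-yl)cyclopentan-1-ol | C#CC[C@H](O)[C@@H]1[C@@](C)(CC=C)CC[C@@]1(O)C(C)C | intermediate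
11 | 4-bromophenol | Oc1ccc(Br)cc1 | starting material
12 | carbon dioxide | O=C=O | starting material
13 | 4-[(tert-butyldimethylsilyl)oxy]benzoic acid | CC(C)(C)[Si](C)(C)Oc1ccc(cc1)C(O)=O | intermediate
14 | (1S)-1-[(1S,2R,5R)-2-hydroxy-5-methyl-2-(propan-2-yl)-5-(prop-2-en-1-yl)cyclopentyl]but-3-yn-1-yl 4-[(tert-butyldimethylsilyl)oxy]benzoate | C#CC[C@H](OC(=O)c1ccc(O[Si](C)(C)C(C)(C)C)cc1)[C@@H]2[C@@](C)(CC=C)CC[C@@]2(O)C(C)C | intermediate
15 | (1S)-1-[(1S,2R,5R)-2-hydroxy-5-methyl-5-(2-oxoethyl)-2-(propan-2-yl)cyclopentyl]but-3-yn-1-yl 4-[(tert-butyldimethylsilyl)oxy]benzoate | C#CC[C@H](OC(=O)c1ccc(O[Si](C)(C)C(C)(C)C)cc1)[C@@H]2[C@@](C)(CC=O)CC[C@@]2(O)C(C)C | intermediate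
16 | (3R,3aS,4S,7S,8aR)-3,7-dihydroxy-8a-methyl-6-methylidene-3-(propan-2-yl)decahydroazulen-4-yl 4-[(tert-butyldimethylsilyl)oxy]benzoate | C=C1C[C@H](OC(=O)c2ccc(O[Si](C)(C)C(C)(C)C)cc2)[C@@H]3[C@](C)(CC[C@@]3(O)C(C)C)C[C@@H]1O | intermediate
17 | ferugin | C=C1C[C@H](OC(=O)c2ccc(O)cc2)[C@@H]2[C@](C)(CC[C@@]2(O)C(C)C)C[C@@H]1O | target

## Step count and risks

Total steps: 10. Longest linear sequence: 8 (steps 1, 2, 4, 5, 7, 8, 9, 10).

Steps most likely to fail:

1. **Step 9 (7-exo-dig ketyl–alkyne cyclisation).** The closure is slow, so simple aldehyde reduction or pinacol coupling may win. Fallback: convert the alkyne of 14 into the 2-iodo-1-alkene (B-iodo-9-BBN, then AcOH), ozonise, and close the same C8–C9 bond by an intramolecular Ni/Cr Nozaki–Hiyama–Kishi reaction.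
2. **Step 4 (aldol).** The methyl-versus-allyl facial bias at C5 is weak, and but-3-ynal is fragile. Fallback: build C1 by Cu–NHC conjugate addition of diisobutyl[1-(trimethylsilyl)vinyl]aluminium to 3-methylcyclopent-2-enone, so the C1 substituent is far larger than methyl during the aldol. Then protodesilylate and use hydroboration–oxidation and oxidation in place of ozonolysis to reach the same CH2CHO arm.
3. **Step 5 (isopropyl addition).** The hindered, enolisable β-hydroxy ketone may undergo reduction, enolisation or retro-aldol. Fallback: samarium Barbier addition of 2-iodopropane (SmI2, HMPA, catalytic NiI2), which is non-basic and works through an organosamarium rather than a Grignard reagent.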